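**Strategy**

The piperidine is traced back to a temporary chroman-2-ol in which the phenol oxygen ortho to C8 of the benzo ring (the later O1 of the chromone) holds C2' as a lactol. The key step, an aminocatalytic formal [4+2] annulation of benzyloxyacetaldehyde with an ortho-quinone methide, closes this dihydropyran ring by forging the C3'–C4' bond and sets both stereocentres; its precursor is an open-chain 1-aryl-3-aminopropan-1-ol. It exploits the benzylic C4' on the electron-rich ring and the 1,2-relationship of N1'–C2' and O–C3'. Hydrogenolysis then passes C2' from oxygen to N1', and the freed phenol carries the chromone annulation.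

Key step: step 3

Remark: primed locants (N1', C2' to C6') refer to the piperidine ring and unprimed ones to the chromone; the sense of induction in step 3 is assigned by analogy with known enamine additions, and the enantiomeric catalyst would be used if the lactol formed in the mirror-image series.

Remark: compounds 1, 2, 5 and 16 and the catalyst of step 3 are taken to be commercially available.

**Route**

Step 1
Reactants: 1 2-hydroxy-4,6-dimethoxybenzaldehyde; 2 N-benzyl-N-methylacetamide
Product: 3 N-benzyl-3-hydroxy-3-(2-hydroxy-4,6-dimethoxyphenyl)-N-methylpropanamide (racemic)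
Conditions: LiN(iPr)2 (2.3 equiv), 2 (2.3 equiv), THF, −78 °C; then 1, −78 to −40 °C; aq. NH4Cl
Reagents that add atoms: none
Why: Directed aldol addition of the preformed lithium amide enolate to the aldehyde should proceed once the phenol has consumed one equivalent of enolate, the chelated aldolate being quenched cold to suppress retro-aldol cleavage; the carbinol centre is racemic and is erased in step 3.

Step 2
Reactants: 3 N-benzyl-3-hydroxy-3-(2-hydroxy-4,6-dimethoxyphenyl)-N-methylpropanamide
Product: 4 2-{3-[benzyl(methyl)amino]-1-hydroxypropyl}-3,5-dimethoxyphenol (racemic)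
Conditions: LiAlH4 (4 equiv), THF, 0 °C to rt; aq. KNaC4H4O6 work-up, product used crude
Reagents that add atoms: none
Why: LiAlH4 reduces the tertiary amide to the tertiary amine (amide reduction) while phenol and carbinol are held as aluminates, and the non-acidic work-up avoids ionization of the acid-labile benzylic alcohol.

Step 3
Reactants: 4 2-{3-[benzyl(methyl)amino]-1-hydroxypropyl}-3,5-dimethoxyphenol; 5 benzyloxyacetaldehyde
Product: 7 (3S,4R)-3-(benzyloxy)-4-{2-[benzyl(methyl)amino]ethyl}-5,7-dimethoxy-3,4-dihydro-2H-chromen-2-ol (lactol; both C2 epimers), via ortho-quinone methide 6 (not isolated)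
Conditions: (R)-2-[diphenyl(trimethylsilyloxy)methyl]pyrrolidine (20 mol%), PhCO2H (1.2 equiv), 5 (3 equiv), CHCl3, 0 °C to rt
Reagents that add atoms: none
Why: Benzoic acid holds the tertiary amine of 4 as its salt and promotes loss of water from the electron-rich ortho-hydroxybenzylic alcohol to ortho-quinone methide 6, while 5 condenses with the secondary amine catalyst to the E-enamine. The enamine carbon (later C3') adds to the methide carbon (later C4') and the phenoxide then closes on the iminium carbon (later C2'), an asynchronous inverse-electron-demand oxa-[4+2] annulation; hydrolysis of the cyclic N,O-acetal releases lactol 7 and the catalyst. The closest known reaction type is the aminocatalytic formal [4+2] annulation (Michael addition–hemiacetalization) of aldehydes with ortho-quinone methides generated in situ. One ring is closed, the six-membered dihydropyran of the chroman-2-ol, by the new C3'–C4' bond together with the temporary O–C2' bond (the latter a 6-exo-trig addition of the phenoxide to the iminium ion). C3' is controlled by the diphenyl(trimethylsilyloxy)methyl group, which shields one face of the enamine, and C4' by the endo-type synclinal approach to the E-configured methide, which places the benzyloxy group and the aminoethyl chain trans on the chroman ring, the arrangement that becomes cis (3S,4R) on the piperidine. The step needs interception of 6 faster than its tautomerization to the styrene and C- rather than O-alkylation of the aldehyde; the excess of 5, the low temperature and the protonated, non-nucleophilic side-chain amine should secure this.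

Step 4
Reactants: 7 (3S,4R)-3-(benzyloxy)-4-{2-[benzyl(methyl)amino]ethyl}-5,7-dimethoxy-3,4-dihydro-2H-chromen-2-ol
Product: 10 2-[(3S,4R)-3-hydroxy-1-methylpiperidin-4-yl]-3,5-dimethoxyphenol, via amino lactol 8 (not isolated), via O-benzyl piperidine 9 (not isolated)
Conditions: H2 (4 bar), Pd(OH)2/C, AcOH (3 equiv), MeOH, rt
Reagents that add atoms: none
Why: Hydrogenolysis removes the N-benzyl group, the secondary amine condenses with the lactol carbon and the resulting iminium ion is reduced in the same pot (reductive amination), which moves C2' from oxygen to N1' and frees the phenol, and the O-benzyl ether is cleaved under the same conditions; C4' is untouched and C3' should be retained because the iminium ion is reduced faster than it tautomerizes.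

Step 5
Reactants: 10 2-[(3S,4R)-3-hydroxy-1-methylpiperidin-4-yl]-3,5-dimethoxyphenol
Product: 12 (3S,4R)-4-(3-acetyl-2-hydroxy-4,6-dimethoxyphenyl)-1-methylpiperidin-3-yl acetate, via diacetate 11 (not isolated)
Conditions: Ac2O (4 equiv), BF3·OEt2 (6 equiv), CH2Cl2, 0 °C to rt; aq. Na2CO3
Reagents that add atoms: acetic anhydride CC(=O)OC(C)=O
Why: Both hydroxyls are acetylated and BF3 then drives the Fries rearrangement of the aryl acetate to C3 of the aryl ring, the only free position ortho to the phenol, where the ketone is held as a difluoroboron chelate until work-up, the amine being masked as its BF3 adduct.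

Step 6
Reactants: 12 (3S,4R)-4-(3-acetyl-2-hydroxy-4,6-dimethoxyphenyl)-1-methylpiperidin-3-yl acetate
Product: 14 8-[(3S,4R)-3-hydroxy-1-methylpiperidin-4-yl]-5,7-dimethoxy-2-methyl-4H-chromen-4-one, via 1,3-diketone 13 (not isolated)
Conditions: NaH (6 equiv), EtOAc, THF, reflux; then conc. HCl, rt
Reagents that add atoms: ethyl acetate CCOC(C)=O
Why: Claisen condensation of the methyl ketone enolate with ethyl acetate gives the 1,3-diketone (the ethoxide set free also cleaves the alkyl acetate), and acid closes the pyranone ring onto the only free ortho phenol by cyclodehydration, which fixes the piperidine at C8 of the 2-methylchromone.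

Step 7
Reactants: 14 8-[(3S,4R)-3-hydroxy-1-methylpiperidin-4-yl]-5,7-dimethoxy-2-methyl-4H-chromen-4-one
Product: 15 rohitukine (5,7-dihydroxy-8-[(3S,4R)-3-hydroxy-1-methylpiperidin-4-yl]-2-methyl-4H-chromen-4-one)
Conditions: pyridine hydrochloride (30 equiv), melt, 180 °C
Reagents that add atoms: none
Why: Molten pyridine hydrochloride cleaves both aryl methyl ethers by chloride attack on the protonated ether (demethylation), which should leave the amino alcohol and its two stereocentres untouched.

Step 8
Reactants: 15 rohitukine; 16 3,4-dimethoxybenzoyl chloride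
Product: 18 chrotacumine D, via tris(3,4-dimethoxybenzoate) 17 (not isolated)
Conditions: 16 (4 equiv), DMAP (0.2 equiv), pyridine, 60 °C; then MeOH, K2CO3 (0.3 equiv), 0 °C
Reagents that add atoms: none
Why: Exhaustive DMAP-catalysed acylation esterifies the hindered secondary alcohol together with the phenols, and brief carbonate-catalysed methanolysis then removes only the far more labile aryl esters at O5 and O7, so the alkyl 3,4-dimethoxybenzoate at C3' remains with its configuration unchanged.

**Compound list**

1 | 2-hydroxy-4,6-dimethoxybenzaldehyde | O=Cc1c(O)cc(OC)cc1OC | starting material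
2 | N-benzyl-N-methylacetamide | CC(=O)N(C)Cc1ccccc1 | starting material
3 | N-benzyl-3-hydroxy-3-(2-hydroxy-4,6-dimethoxyphenyl)-N-methylpropanamide (racemic) | CN(Cc1ccccc1)C(=O)CC(O)c1c(O)cc(OC)cc1OC | intermediate
4 | 2-{3-[benzyl(methyl)amino]-1-hydroxypropyl}-3,5-dimethoxyphenol (racemic) | CN(CCC(O)c1c(O)cc(OC)cc1OC)Cc1ccccc1 | intermediate
5 | benzyloxyacetaldehyde | O=CCOCc1ccccc1 | starting material
6 | 6-{3-[benzyl(methyl)amino]propylidene}-3,5-dimethoxycyclohexa-2,4-dien-1-one (ortho-quinone methide) | CN(CCC=C1C(=O)C=C(OC)C=C1OC)Cc1ccccc1 | intermediate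
7 | (3S,4R)-3-(benzyloxy)-4-{2-[benzyl(methyl)amino]ethyl}-5,7-dimethoxy-3,4-dihydro-2H-chromen-2-ol | OC1Oc2cc(OC)cc(OC)c2[C@@H](CCN(C)Cc2ccccc2)[C@@H]1OCc1ccccc1 | intermediate
8 | (3S,4R)-3-(benzyloxy)-5,7-dimethoxy-4-[2-(methylamino)ethyl]-3,4-dihydro-2H-chromen-2-ol | OC1Oc2cc(OC)cc(OC)c2[C@@H](CCNC)[C@@H]1OCc1ccccc1 | intermediate
9 | 2-[(3S,4R)-3-(benzyloxy)-1-methylpiperidin-4-yl]-3,5-dimethoxyphenol | O(Cc1ccccc1)[C@@H]1CN(C)CC[C@@H]1c1c(O)cc(OC)cc1OC | intermediate
10 | 2-[(3S,4R)-3-hydroxy-1-methylpiperidin-4-yl]-3,5-dimethoxyphenol | O[C@@H]1CN(C)CC[C@@H]1c1c(O)cc(OC)cc1OC | intermediate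
11 | (3S,4R)-4-[2-(acetyloxy)-4,6-dimethoxyphenyl]-1-methylpiperidin-3-yl acetate | CC(=O)O[C@@H]1CN(C)CC[C@@H]1c1c(OC(C)=O)cc(OC)cc1OC | intermediate
12 | (3S,4R)-4-(3-acetyl-2-hydroxy-4,6-dimethoxyphenyl)-1-methylpiperidin-3-yl acetate | CC(=O)O[C@@H]1CN(C)CC[C@@H]1c1c(O)c(C(C)=O)c(OC)cc1OC | intermediate
13 | 1-{2-hydroxy-3-[(3S,4R)-3-hydroxy-1-methylpiperidin-4-yl]-4,6-dimethoxyphenyl}butane-1,3-dione | O[C@@H]1CN(C)CC[C@@H]1c1c(O)c(C(=O)CC(C)=O)c(OC)cc1OC | intermediate
14 | 8-[(3S,4R)-3-hydroxy-1-methylpiperidin-4-yl]-5,7-dimethoxy-2-methyl-4H-chromen-4-one | O[C@@H]1CN(C)CC[C@@H]1c1c(OC)cc(OC)c2c(=O)cc(C)oc12 | intermediate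
15 | rohitukine, 5,7-dihydroxy-8-[(3S,4R)-3-hydroxy-1-methylpiperidin-4-yl]-2-methyl-4H-chromen-4-one | O[C@@H]1CN(C)CC[C@@H]1c1c(O)cc(O)c2c(=O)cc(C)oc12 | intermediate
16 | 3,4-dimethoxybenzoyl chloride | COc1ccc(C(=O)Cl)cc1OC | starting material
17 | (3S,4R)-4-[5,7-bis(3,4-dimethoxybenzoyloxy)-2-methyl-4-oxo-4H-chromen-8-yl]-1-methylpiperidin-3-yl 3,4-dimethoxybenzoate | COc1ccc(C(=O)O[C@@H]2CN(C)CC[C@@H]2c2c(OC(=O)c3ccc(OC)c(OC)c3)cc(OC(=O)c3ccc(OC)c(OC)c3)c3c(=O)cc(C)oc23)cc1OC | intermediate
18 | chrotacumine D, (3S,4R)-4-(5,7-dihydroxy-2-methyl-4-oxo-4H-chromen-8-yl)-1-methylpiperidin-3-yl 3,4-dimethoxybenzoate | COc1ccc(C(=O)O[C@@H]2CN(C)CC[C@@H]2c2c(O)cc(O)c3c(=O)cc(C)oc23)cc1OC | target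

**Step count and risks**

Total steps: 8. Longest linear sequence: 8 steps (1 to 18).

1. Step 3. The quinone methide may tautomerize to the ortho-hydroxystyrene or oligomerize before the enamine intercepts it, and facial or diastereocontrol may erode if both geometries of the methide react. The fallback sets out from 4 and returns at 7. Treatment of 4 with p-TolSO2Na in aqueous formic acid should give sulfone F1, a stable precursor that releases the quinone methide with Cs2CO3 under basic conditions. In the presence of a chiral isothiourea (benzotetramisole), the ammonium enolate of benzyloxyacetic acid (activated with pivaloyl chloride and iPr2NEt) should add to it and lactonize (Michael addition–lactonization) to dihydrocoumarin F2. Its C3 centre can be equilibrated to the trans isomer with DBU. Reduction with iBu2AlH at −78 °C then gives lactol 7.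

2. Step 4. After N-debenzylation the cyclic iminium ion may tautomerize to the enamine and lose the C3' configuration or benzyl alcohol before it is reduced, and hydrogenolysis of the O-benzyl ether may stall in the presence of the amine. The fallback sets out from 7 and returns at 10. Oxidation of the lactol with Ag2CO3 on Celite should give lactone F2. Hydrogenolysis (H2, Pd(OH)2/C) then removes both benzyl groups while the liberated secondary amine opens the aryl lactone by O-to-N acyl transfer to hydroxy lactam F3, a path that never passes through an iminium ion. LiAlH4 reduces the lactam to 10.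

3. Step 1. Conversion may stay low because the lithium phenoxide formed first deactivates the aldehyde, and the aldol addition may revert on warming. The fallback sets out from 1 and returns at 3. Silylation (TBSCl, imidazole) gives silyl ether F4, a neutral and more electrophilic aldehyde. Addition of the lithium enolate of 2 gives silylated aldol adduct F5, and Bu4NF buffered with AcOH removes the silyl group to give 3.

**Further compounds**

F1 | step 3 | 2-{3-[benzyl(methyl)amino]-1-[(4-methylphenyl)sulfonyl]propyl}-3,5-dimethoxyphenol (racemic) | CN(CCC(c1c(O)cc(OC)cc1OC)S(=O)(=O)c1ccc(C)cc1)Cc1ccccc1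
F2 | step 3 | (3S,4R)-3-(benzyloxy)-4-{2-[benzyl(methyl)amino]ethyl}-5,7-dimethoxy-3,4-dihydro-2H-chromen-2-one | O=C1Oc2cc(OC)cc(OC)c2[C@@H](CCN(C)Cc2ccccc2)[C@@H]1OCc1ccccc1
F3 | step 4 | (3S,4R)-3-hydroxy-4-(2-hydroxy-4,6-dimethoxyphenyl)-1-methylpiperidin-2-one | O[C@@H]1C(=O)N(C)CC[C@@H]1c1c(O)cc(OC)cc1OC
F4 | step 1 | 2-{[tert-butyl(dimethyl)silyl]oxy}-4,6-dimethoxybenzaldehyde | O=Cc1c(O[Si](C)(C)C(C)(C)C)cc(OC)cc1OC
F5 | step 1 | N-benzyl-3-(2-{[tert-butyl(dimethyl)silyl]oxy}-4,6-dimethoxyphenyl)-3-hydroxy-N-methylpropanamide (racemic) | CN(Cc1ccccc1)C(=O)CC(O)c1c(O[Si](C)(C)C(C)(C)C)cc(OC)cc1OC
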